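Which flask ends highest in Z, and does the cool start of Monday's still show at its end?

| flask | J | Q | temperature | remark | time |
|---|---|---|---|---|---|
| zeta | 1.3 mM | 0.30 mM | 35 °C | run made earlier |  |
| alpha | 3 mM | 0.30 mM | 65 °C | run made earlier |  |
| epsilon | 2 mM | 0.45 mM | 35 °C | run made earlier |  |
| Monday's | 2.0 mM | 0.30 mM |  | at 40 °C until 2.0 min, from then on at 90 °C | 10 min |
| Saturday's | 2.0 mM | 0.30 mM | 65 °C |  | 10 min |
| Friday's | 2.0 mM | 0.30 mM | 40 °C |  | 10 min |
| Thursday's | 2.0 mM | 0.30 mM | 90 °C |  | 10 min |

| run | time / min | Z / % |
|---|---|---|
| zeta | 2.00 | 42 |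
| zeta | 4.00 | 41 |
| zeta | 6.00 | 41 |
| zeta | 8.00 | 37 |
| zeta | 20.0 | 36 |
| zeta | 25.0 | 41 |
| alpha | 0.417 | 16 |
| alpha | 1.33 | 16 |
| alpha | 2.00 | 14 |
| alpha | 3.00 | 16 |
| alpha | 5.00 | 14 |
| alpha | 6.00 | 12 |
| epsilon | 6.00 | 40 |
| epsilon | 12.0 | 41 |
| epsilon | 20.0 | 40 |
| epsilon | 25.0 | 40 |

(scatter of a reading: 2 percentage points)

- the flask that comes out highest in amount of Z, in percent of the J charged, or "all alike" when all lie within 1.5 percentage points (Monday's / Saturday's / Friday's / Thursday's / all alike)
- Z at the end, in percent of the J charged, Monday's
- Z at the end, in percent of the J charged, Saturday's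
- Z at the end, in percent of the J charged, Friday's
- Z at the end, in percent of the J charged, Thursday's



Examiner: How long does such a flask take to reach its level?

Candidate: I read that from the first reading already on the level, and call that time the settling time, a reading that carries the scatter of the runs. In the zeta run Z is 42% at 2.00 min and 41% at 25.0 min, a difference inside the scatter of 2 percentage points. In the alpha run, at 65 °C, Z is 16% at 0.417 min.

Examiner: What do you do with that bound?

Candidate: I count. Monday's stays 8.00 min at 90 °C, and 19.2 settling times of the alpha run fit into that stage. That number is the hot count, the time a flask spends at its last temperature divided by the settling time.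

Examiner: But that settling time belongs to 65 °C and 3 mM of J.

Candidate: Yes, so I am assuming that the hotter flask is no slower and that the charge of J matters little. The count is large enough to bear some error.

Examiner: Suppose the level is a dead catalyst rather than an equilibrium. What is your count worth then?

Candidate: Nothing, and these readings can't exclude that. The two runs at 35 °C have nearly the same ratio of c(J) to c(Q). I still commit to a reversible level, that is, thermodynamic control. On that view the hot stage outlasts the settling time, so Monday's should end with Thursday's. Z reads 40% at first in the epsilon run at 35 °C and 16% at first in the alpha run at 65 °C, lower in the alpha run, though the two runs differ in their charges too, so I expect Friday's, the coolest of the flasks at 40 °C, to end highest.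

The forecast reads the level differently, as a limit set by the catalyst: “Monday's makes its Z within 2 min at 40 °C and keeps it”. It gives 25% for Monday's (range 6% to 28%), 22% for Saturday's, 25.5% for Friday's and 19% for Thursday's, with Friday's highest. On Monday's my reckoning parts from it.

The flasks give 7.08% for Monday's, 15.7% for Saturday's, 34.3% for Friday's and 7.08% for Thursday's, so Friday's is highest.

    J + Q ⇌ Z + Q, rate k1*[J]*[Q] forward; the back reaction follows from the equilibrium constant (K = 1.00, k = 49.0 M⁻¹ s⁻¹, Ea = 39.0 kJ mol⁻¹, ΔH = −39.0 kJ mol⁻¹)
    J + Q ⇌ X + Q, rate k2*[J]*[Q] forward; the back reaction follows from the equilibrium constant (K = 0.920, k = 21.0 M⁻¹ s⁻¹, Ea = 43.0 kJ mol⁻¹, ΔH = −6.00 kJ mol⁻¹)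
    (constants at 40 °C)

Monday's held Z 37.8% at 2.00 min, yet by 5.00 min it held 7.08%, and with its hot count of 19.2 it ended level with Thursday's. The forecast's 25% for Monday's stands 18 points above that. The same count on the neighbouring flask, Friday's charge run at 65 °C for the whole 10 min, gives 24.0 settling times of the alpha run. At 10.0 min that flask held Z 15.7%, with J at 47% and X at 36.8%.

The readings stem from a simulated flask on assumed constants; the scatter is artificial.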